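**Plan**

Numbering: ring A (oxepane) O1–C2(Me2)–C3(OH)–C4–C5–C6(Me)–C7; ring B C6–C7–C8–C9–C10(OH,Me)–C11; bridge C12–C13; ring C C14–C15(Me)=C16–C17–C18–C23; ring D C18–C19(OH,Me)–C20–C21–C22(Me2)–C23.
Retrosynthesis: both tertiary carbinols (C10, C19) go back through exocyclic methylenes to ketones; rings A and B are cut at O1–C2 and C6–C11 to an acyclic (3S,6S,7S)-diepoxide bearing a C10=C11 enol silane; C11–C12 is cut (cross-metathesis, then 1,4-hydrosilylation); ring C is cut at C14–C23 and C17–C18 (Diels–Alder reaction on 4,4-dimethylcyclohexenone).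
Forward: ring C is fused to ring D first (cis-decalone), the diepoxy chain is joined at C11=C12, then one cascade closes ring A (O1–C2) and, last of all, ring B (C6–C11); a double methylenation and a double hydration finish.
Stereochemistry: C14, C18, C23 from an endo, catalyst-controlled Diels–Alder reaction; C3, C6, C7 from a double Shi epoxidation; C6 (inversion) and C11 (chair, equatorial) in the cascade; C10 and C19 from oxygen delivery to the open face of each exocyclic alkene.
Enabling feature: in rings A/B the ether oxygen O1 joins the fully substituted C2 (next to carbinol C3) to C7, the C6–C11 bond lies anti to C7–O1 across the trans ring fusion, and C10 is oxygenated; this is the imprint of two epoxides (C2–C3, C6–C7) opened in turn through an epoxonium ion by a C10=C11 π-nucleophile.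

Key step: step 11

Assumption: the (S)-oxazaborolidine/AlBr3 Lewis acid of step 3 is taken to deliver the diene to the enone face that gives 6 as drawn; if the sense of induction is the opposite, the (R)-configured catalyst is used with no other change.

**Route**

Step 1
Reactants: 1 pent-4-enoyl chloride; 2 tributyl(vinyl)stannane
Product: 3 hepta-1,6-dien-3-one
Conditions: Pd(PPh3)4 (2 mol %), THF, 60 °C
Reagents that add atoms: none
Why: Stille acyl coupling (acid chloride adds to zerovalent palladium, vinyl transfer from tin) should give the vinyl ketone directly, the isolated terminal alkene being a spectator.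

Step 2
Reactants: 3 hepta-1,6-dien-3-one
Product: 4 tert-butyl{[(3Z)-hepta-1,3,6-trien-3-yl]oxy}dimethylsilane
Conditions: TBSOTf, Et3N, CH2Cl2, −78 → 0 °C
Reagents that add atoms: tert-butyldimethylsilyl trifluoromethanesulfonate, CC(C)(C)[Si](C)(C)OS(=O)(=O)C(F)(F)F
Why: Soft enolization toward the only enolizable carbon (C14) should give the 2-silyloxydiene as the (Z)-enol ether (the isomer free of allylic strain between C13 and the vinyl group), which places C13 on the outside of the s-cis diene.

Step 3
Reactants: 4 tert-butyl{[(3Z)-hepta-1,3,6-trien-3-yl]oxy}dimethylsilane; 5 4,4-dimethylcyclohex-2-en-1-one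
Product: 6 (4aR,5S,8aS)-6-[(tert-butyldimethylsilyl)oxy]-4,4-dimethyl-5-(prop-2-en-1-yl)-3,4,4a,5,8,8a-hexahydronaphthalen-1(2H)-one
Conditions: (S)-tetrahydro-1-(2-methylphenyl)-3,3-diphenyl-1H,3H-pyrrolo[1,2-c][1,3,2]oxazaborole (20 mol %), AlBr3 (16 mol %), CH2Cl2, −78 → −40 °C; Et3N quench
Reagents that add atoms: none
Why: Lewis acid catalysed Diels–Alder reaction in which the 2-silyloxy group makes C14 the nucleophilic diene terminus, so it should bond to the enone β-carbon C23 (and C17 to C18); the endo transition state gives the cis ring fusion with C13 cis to ring D, and the chiral cationic oxazaborolidine on the carbonyl screens one enone face and so sets C14, C18 and C23.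

Step 4
Reactants: 6 (4aR,5S,8aS)-6-[(tert-butyldimethylsilyl)oxy]-4,4-dimethyl-5-(prop-2-en-1-yl)-3,4,4a,5,8,8a-hexahydronaphthalen-1(2H)-one
Product: 7 (4aR,5S,8aS)-4,4-dimethyl-1-oxo-5-(prop-2-en-1-yl)-1,2,3,4,4a,5,8,8a-octahydronaphthalen-6-yl trifluoromethanesulfonate
Conditions: CsF, PhNTf2, DME, 23 °C
Reagents that add atoms: N-phenylbis(trifluoromethanesulfonimide), O=S(=O)(N(c1ccccc1)S(=O)(=O)C(F)(F)F)C(F)(F)F
Why: Fluoride-induced desilylation with in situ triflation exchanges Si for Tf on the same oxygen, so the C15=C16 position fixed by the cycloaddition is kept; the weakly basic medium should not epimerize C18 next to the ketone.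

Step 5
Reactants: 7 (4aR,5S,8aS)-4,4-dimethyl-1-oxo-5-(prop-2-en-1-yl)-1,2,3,4,4a,5,8,8a-octahydronaphthalen-6-yl trifluoromethanesulfonate
Product: 8 (4aR,5S,8aS)-4,4,6-trimethyl-5-(prop-2-en-1-yl)-3,4,4a,5,8,8a-hexahydronaphthalen-1(2H)-one
Conditions: MeZnCl, Pd(PPh3)4 (5 mol %), THF, 50 °C
Reagents that add atoms: methylzinc chloride, C[Zn]Cl
Why: Negishi coupling of the enol triflate should install the C15 methyl group with the double bond in place; the organozinc reagent neither adds to the ketone nor epimerizes C18.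

Step 6
Reactants: 9 geranyl bromide; 10 N-methoxy-N-methylacetamide
Product: 12 (4E)-N-methoxy-N,5,9-trimethyldeca-4,8-dienamide, via lithium enolate 11 (not isolated)
Conditions: LDA, THF, −78 °C; then 9, −78 → −20 °C
Reagents that add atoms: none
Why: SN2 alkylation of the amide enolate by the primary allylic bromide should add C9–C10 to the geranyl unit and keep the (E)-alkene.

Step 7
Reactants: 12 (4E)-N-methoxy-N,5,9-trimethyldeca-4,8-dienamide
Product: 13 N-methoxy-N-methyl-3-{(2S,3S)-3-methyl-3-[2-((2S)-3,3-dimethyloxiran-2-yl)ethyl]oxiran-2-yl}propanamide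
Conditions: 1,2:4,5-di-O-isopropylidene-β-L-erythro-2,3-hexodiulo-2,6-pyranose (ent-Shi ketone, 0.4 equiv), Oxone, K2CO3, Bu4NHSO4, MeCN/dimethoxymethane/aq. Na2B4O7–EDTA, 0 °C
Reagents that add atoms: potassium peroxymonosulfate (Oxone), [K+].[O-]S(=O)(=O)OO
Why: Shi epoxidation (dioxirane, spiro transition state) of both electron-rich trisubstituted alkenes; the L-fructose-derived ketone gives the mirror image of the usual (R,R) sense, so the (3S)- and (6S,7S)-epoxides should result, which sets C3, C6 and C7.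

Step 8
Reactants: 13 N-methoxy-N-methyl-3-{(2S,3S)-3-methyl-3-[2-((2S)-3,3-dimethyloxiran-2-yl)ethyl]oxiran-2-yl}propanamide
Product: 14 5-{(2S,3S)-3-methyl-3-[2-((2S)-3,3-dimethyloxiran-2-yl)ethyl]oxiran-2-yl}pent-1-en-3-one
Conditions: CH2=CHMgBr, THF, −78 → 0 °C; inverse quench into cold aq. citric acid buffer (pH 4); used at once
Reagents that add atoms: vinylmagnesium bromide, C=C[Mg]Br
Why: Weinreb ketone synthesis should stop at mono-addition; the trisubstituted epoxides tolerate the Grignard reagent at low temperature, and the acidic inverse quench keeps the released amine from adding to the vinyl ketone.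

Step 9
Reactants: 8 (4aR,5S,8aS)-4,4,6-trimethyl-5-(prop-2-en-1-yl)-3,4,4a,5,8,8a-hexahydronaphthalen-1(2H)-one; 14 5-{(2S,3S)-3-methyl-3-[2-((2S)-3,3-dimethyloxiran-2-yl)ethyl]oxiran-2-yl}pent-1-en-3-one
Product: 15 (4aR,5S,8aS)-5-[(2E)-6-{(2S,3S)-3-methyl-3-[2-((2S)-3,3-dimethyloxiran-2-yl)ethyl]oxiran-2-yl}-4-oxohex-2-en-1-yl]-4,4,6-trimethyl-3,4,4a,5,8,8a-hexahydronaphthalen-1(2H)-one
Conditions: second-generation Hoveyda–Grubbs catalyst (H2IMes)Cl2Ru(=CH-C6H4-2-OiPr) (5 mol %), 14 (1.5 equiv), CH2Cl2, 40 °C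
Reagents that add atoms: none
Why: Olefin cross-metathesis between a terminal alkene and an electron-poor vinyl ketone should be selective for the (E)-enone cross product (C11=C12); the trisubstituted ring alkene, the epoxides and the ring D ketone are spectators.

Step 10
Reactants: 15 (4aR,5S,8aS)-5-[(2E)-6-{(2S,3S)-3-methyl-3-[2-((2S)-3,3-dimethyloxiran-2-yl)ethyl]oxiran-2-yl}-4-oxohex-2-en-1-yl]-4,4,6-trimethyl-3,4,4a,5,8,8a-hexahydronaphthalen-1(2H)-one
Product: 16 (4aR,5S,8aS)-5-[(3Z)-6-{(2S,3S)-3-methyl-3-[2-((2S)-3,3-dimethyloxiran-2-yl)ethyl]oxiran-2-yl}-4-[(triethylsilyl)oxy]hex-3-en-1-yl]-4,4,6-trimethyl-3,4,4a,5,8,8a-hexahydronaphthalen-1(2H)-one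
Conditions: Et3SiH, RhCl(PPh3)3 (2 mol %), benzene, 50 °C
Reagents that add atoms: triethylsilane, CC[SiH](CC)CC
Why: Rhodium-catalysed 1,4-hydrosilylation of the enone through its s-cis conformer should give the regiodefined (Z)-silyl enol ether C10=C11, which enolization could not give selectively because C9 and C11 would both be methylene groups; the hindered saturated ketone reacts far more slowly.

Step 11
Reactants: 16 (4aR,5S,8aS)-5-[(3Z)-6-{(2S,3S)-3-methyl-3-[2-((2S)-3,3-dimethyloxiran-2-yl)ethyl]oxiran-2-yl}-4-[(triethylsilyl)oxy]hex-3-en-1-yl]-4,4,6-trimethyl-3,4,4a,5,8,8a-hexahydronaphthalen-1(2H)-one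
Product: 19 rings A–D diketone (C10 and C19 ketones; O–C3 triethylsilyl ether), via epoxonium triflate 17 (not isolated), via silyloxocarbenium triflate 18 (not isolated)
Conditions: Et3SiOTf (1.0 equiv), 2,6-di-tert-butyl-4-methylpyridine, CH2Cl2 (0.005 M), −78 °C; aq. NaHCO3
Reagents that add atoms: triethylsilyl trifluoromethanesulfonate, CC[Si](CC)(CC)OS(=O)(=O)C(F)(F)F
Why: Et3SiOTf silylates the accessible C2–C3 epoxide, the oxygen of the C6–C7 epoxide opens it at the tertiary carbon C2 to give the bicyclic epoxonium ion 17, C11 of the enol silane attacks the tertiary carbon C6 with inversion, and the silyloxocarbenium ion 18 returns its silyl group to triflate, so the promoter is regenerated and its own silyl group ends on O–C3. The closest known reaction type is the silyl-triflate-promoted tandem oxa-/carbacyclization of 1,5-diepoxides terminated by enol silanes, which gives trans-fused oxepane–cyclohexanones. Ring A closes by endo opening of the activated epoxide by the neighbouring epoxide oxygen (O1–C2, seven-membered in the product); ring B closes last by 6-endo attack of the C10=C11 π-bond on C6 with endo opening of the epoxonium ion. C3 and C7 keep the configuration set by the epoxidation because their C–O bonds are never broken, C6 is inverted stereospecifically so that the E-epoxide becomes the trans ring fusion (C6–CH3 anti to H–C7), and C11 is set by the chair transition state in which the (Z)-enol silane places C12 equatorial, which is also the thermodynamic arrangement next to the C10 ketone. The step needs attack at the tertiary carbons C2 and C6 (not 5-exo closure to tetrahydrofurans), C–C bond formation ahead of other capture of the epoxonium ion, and an untouched ring D ketone; the alkyl substitution at C2 and C6, the non-nucleophilic medium (hindered pyridine, CH2Cl2, −78 °C, high dilution) and the higher Lewis basicity of the epoxides over the hindered ketone should secure this.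

Step 12
Reactants: 19 rings A–D diketone (C10 and C19 ketones; O–C3 triethylsilyl ether)
Product: 20 rings A–D bis(exocyclic methylene) compound (C10=CH2 and C19=CH2; O–C3 triethylsilyl ether)
Conditions: Cp2TiMe2 (6 equiv), toluene, 70 °C, dark
Reagents that add atoms: dimethyltitanocene, C[Ti](C)(C1C=CC=C1)C1C=CC=C1
Why: Petasis methylenation should convert both ketones into exocyclic methylenes under non-basic conditions, so the α-stereocentres C11 and C18 are not epimerized.

Step 13
Reactants: 20 rings A–D bis(exocyclic methylene) compound (C10=CH2 and C19=CH2; O–C3 triethylsilyl ether)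
Product: 21 3-O-triethylsilyl ether of the target
Conditions: Co(acac)2 (0.3 equiv), PhSiH3, O2 (1 atm), THF/i-PrOH, 0 → 23 °C
Reagents that add atoms: dioxygen, O=O
Why: Mukaiyama hydration, in which hydrogen-atom transfer to the two 1,1-disubstituted alkenes should outpace that to the trisubstituted C15=C16 alkene and O2 is captured on the open face of each tertiary centre: at C10 anti to the axial C6 methyl (equatorial OH), at C19 on the convex face syn to H–C18 (the other face is screened by C14), which sets both carbinol centres.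

Step 14
Reactants: 21 3-O-triethylsilyl ether of the target
Product: 22 target
Conditions: HF·pyridine, pyridine, THF, 0 → 23 °C
Reagents that add atoms: none
Why: Fluoride-mediated desilylation should free the C3 hydroxyl; the buffered reagent leaves the tertiary alcohols and the alkene untouched.

**Compound list**

1 | pent-4-enoyl chloride | C=CCCC(=O)Cl | starting material
2 | tributyl(vinyl)stannane | C=C[Sn](CCCC)(CCCC)CCCC | starting material
3 | hepta-1,6-dien-3-one | C=CCCC(=O)C=C | intermediate
4 | tert-butyl{[(3Z)-hepta-1,3,6-trien-3-yl]oxy}dimethylsilane | C=C/C(=C/CC=C)O[Si](C)(C)C(C)(C)C | intermediate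
5 | 4,4-dimethylcyclohex-2-en-1-one | CC1(C)CCC(=O)C=C1 | starting material
6 | (4aR,5S,8aS)-6-[(tert-butyldimethylsilyl)oxy]-4,4-dimethyl-5-(prop-2-en-1-yl)-3,4,4a,5,8,8a-hexahydronaphthalen-1(2H)-one (cis-fused; allyl cis to ring D) | CC(C)(C)[Si](C)(C)OC1=CC[C@H]2[C@@H]([C@@H]1CC=C)C(C)(C)CCC2=O | intermediate
7 | (4aR,5S,8aS)-4,4-dimethyl-1-oxo-5-(prop-2-en-1-yl)-1,2,3,4,4a,5,8,8a-octahydronaphthalen-6-yl trifluoromethanesulfonate | O=S(=O)(OC1=CC[C@H]2[C@@H]([C@@H]1CC=C)C(C)(C)CCC2=O)C(F)(F)F | intermediate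
8 | (4aR,5S,8aS)-4,4,6-trimethyl-5-(prop-2-en-1-yl)-3,4,4a,5,8,8a-hexahydronaphthalen-1(2H)-one | CC1=CC[C@H]2[C@@H]([C@@H]1CC=C)C(C)(C)CCC2=O | intermediate
9 | geranyl bromide, (2E)-1-bromo-3,7-dimethylocta-2,6-diene | CC(C)=CCC/C(C)=C/CBr | starting material
10 | N-methoxy-N-methylacetamide | CC(=O)N(C)OC | starting material
11 | lithium enolate of N-methoxy-N-methylacetamide | [Li]OC(=C)N(C)OC | intermediate
12 | (4E)-N-methoxy-N,5,9-trimethyldeca-4,8-dienamide | CC(C)=CCC/C(C)=C/CCC(=O)N(C)OC | intermediate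
13 | N-methoxy-N-methyl-3-{(2S,3S)-3-methyl-3-[2-((2S)-3,3-dimethyloxiran-2-yl)ethyl]oxiran-2-yl}propanamide | CC1(C)O[C@H]1CC[C@]2(C)O[C@H]2CCC(=O)N(C)OC | intermediate
14 | 5-{(2S,3S)-3-methyl-3-[2-((2S)-3,3-dimethyloxiran-2-yl)ethyl]oxiran-2-yl}pent-1-en-3-one | CC1(C)O[C@H]1CC[C@]2(C)O[C@H]2CCC(=O)C=C | intermediate
15 | (4aR,5S,8aS)-5-[(2E)-6-{(2S,3S)-3-methyl-3-[2-((2S)-3,3-dimethyloxiran-2-yl)ethyl]oxiran-2-yl}-4-oxohex-2-en-1-yl]-4,4,6-trimethyl-3,4,4a,5,8,8a-hexahydronaphthalen-1(2H)-one | CC1=CC[C@H]2[C@@H]([C@@H]1C/C=C/C(=O)CC[C@@H]1O[C@@]1(C)CC[C@@H]1OC1(C)C)C(C)(C)CCC2=O | intermediate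
16 | (Z)-triethylsilyl enol ether (C10=C11) of the diepoxy diketone: (4aR,5S,8aS)-5-[(3Z)-6-{(2S,3S)-3-methyl-3-[2-((2S)-3,3-dimethyloxiran-2-yl)ethyl]oxiran-2-yl}-4-[(triethylsilyl)oxy]hex-3-en-1-yl]-4,4,6-trimethyl-3,4,4a,5,8,8a-hexahydronaphthalen-1(2H)-one | CC1=CC[C@H]2[C@@H]([C@@H]1CC/C=C(\O[Si](CC)(CC)CC)CC[C@@H]1O[C@@]1(C)CC[C@@H]1OC1(C)C)C(C)(C)CCC2=O | intermediate
17 | epoxonium triflate (O1 bonded to C2, C6 and C7; O–C3 triethylsilyl ether; enol silane intact) | CC1=CC[C@H]2[C@@H]([C@@H]1CC/C=C(\O[Si](CC)(CC)CC)CC[C@@H]1[O+]3C(C)(C)[C@@H](O[Si](CC)(CC)CC)CC[C@@]13C)C(C)(C)CCC2=O.[O-]S(=O)(=O)C(F)(F)F | intermediate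
18 | silyloxocarbenium triflate (rings A and B closed; C10=O+–SiEt3) | CC1=CC[C@H]2[C@@H]([C@@H]1CC[C@H]1[C@]3(C)CC[C@H](O[Si](CC)(CC)CC)C(C)(C)O[C@H]3CCC1=[O+][Si](CC)(CC)CC)C(C)(C)CCC2=O.[O-]S(=O)(=O)C(F)(F)F | intermediate
19 | rings A–D diketone (C10 and C19 ketones; O–C3 triethylsilyl ether; trans-fused A/B, C12 equatorial on C11, cis-fused C/D) | CC1=CC[C@H]2[C@@H]([C@@H]1CC[C@H]1[C@]3(C)CC[C@H](O[Si](CC)(CC)CC)C(C)(C)O[C@H]3CCC1=O)C(C)(C)CCC2=O | intermediate
20 | rings A–D bis(exocyclic methylene) compound (C10=CH2 and C19=CH2; O–C3 triethylsilyl ether) | CC1=CC[C@H]2[C@@H]([C@@H]1CC[C@H]1[C@]3(C)CC[C@H](O[Si](CC)(CC)CC)C(C)(C)O[C@H]3CCC1=C)C(C)(C)CCC2=C | intermediate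
21 | 3-O-triethylsilyl ether of the target | CC1=CC[C@H]2[C@@H]([C@@H]1CC[C@H]1[C@]3(C)CC[C@H](O[Si](CC)(CC)CC)C(C)(C)O[C@H]3CC[C@]1(C)O)C(C)(C)CC[C@]2(C)O | intermediate
22 | target | CC1=CC[C@H]2[C@@H]([C@@H]1CC[C@H]1[C@]3(C)CC[C@H](O)C(C)(C)O[C@H]3CC[C@]1(C)O)C(C)(C)CC[C@]2(C)O | target

**Step count**

Total steps: 14. Longest linear sequence: 11 (steps 1–5, then 9–14); steps 6–8 make the second fragment.

**Steps most likely to fail**

Step 3. The enone β-carbon C23 is neopentylic; if bond formation there turns stepwise (Mukaiyama–Michael addition, then ring closure), the chiral Lewis acid may discriminate the enone faces poorly. The fallback sets out from 4 and 5 and returns at 6. The cycloaddition is run with an achiral mixed Lewis acid (AlBr3/AlMe3, toluene/CH2Cl2, low temperature), which should give the racemic endo adduct, that is 6 together with its mirror image ent-6 F1. Addition of lithiated (S)-N,S-dimethyl-S-phenylsulfoximine to the C19 ketone (THF, −78 °C) should give two diastereomers, the β-hydroxysulfoximine of 6 F2 and the β-hydroxysulfoximine of ent-6 F3, separable by chromatography. Heating F2 (toluene, 110 °C) reverses the addition and returns enantiopure 6.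

Step 11. The enol silane may be lost before it is needed (protodesilylation by adventitious acid, or aldol-type capture by the silyl-activated ring D ketone), so that the epoxonium ion collapses along other paths. The fallback sets out from 16 and returns at 20. Fluoride-induced triflation of 16 (CsF, PhNTf2, DME) should give the (Z)-enol triflate F4 with the same double-bond position and geometry. Negishi coupling with (triethylsilyl)methylzinc chloride (Pd(PPh3)4, THF) should give the allylsilane F5, a robust, purely carbon-centred terminator of a class known for such epoxonium cascades. The same Et3SiOTf-promoted cascade should then close ring A and ring B and leave the exocyclic C10 methylene directly, giving the methylene ketone F6. Petasis methylenation of its remaining C19 ketone gives 20.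

Step 13. Hydrogen-atom transfer to the trisubstituted C15=C16 alkene may compete with that to the two 1,1-disubstituted alkenes, or oxygen capture may lack facial control. The fallback sets out from 20 and returns at 21 by an ionic hydration. Hg(OAc)2 in THF/H2O should add only to the two 1,1-disubstituted alkenes, which react far faster than a trisubstituted ring alkene. Water opens each mercurinium ion at the tertiary carbon from the open face to give the bis(acetoxymercurio) diol F7, and NaBH4/NaOH reduces it to 21.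

**Further compounds**

F1 | step 3 | ent-6, (4aS,5R,8aR)-6-[(tert-butyldimethylsilyl)oxy]-4,4-dimethyl-5-(prop-2-en-1-yl)-3,4,4a,5,8,8a-hexahydronaphthalen-1(2H)-one | CC(C)(C)[Si](C)(C)OC1=CC[C@@H]2[C@H]([C@H]1CC=C)C(C)(C)CCC2=O
F2 | step 3 | β-hydroxysulfoximine of 6 (C19 carbinol bearing CH2–S(O)(=NMe)Ph, sulfur S-configured) | CC(C)(C)[Si](C)(C)OC1=CC[C@H]2[C@@H]([C@@H]1CC=C)C(C)(C)CC[C@]2(O)C[S@@](=O)(=NC)c1ccccc1
F3 | step 3 | β-hydroxysulfoximine of ent-6 (diastereomer of F2) | CC(C)(C)[Si](C)(C)OC1=CC[C@@H]2[C@H]([C@H]1CC=C)C(C)(C)CC[C@@]2(O)C[S@@](=O)(=NC)c1ccccc1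
F4 | step 11 | (Z)-enol triflate at C10=C11 of the diepoxy ketone | CC1=CC[C@H]2[C@@H]([C@@H]1CC/C=C(\OS(=O)(=O)C(F)(F)F)CC[C@@H]1O[C@@]1(C)CC[C@@H]1OC1(C)C)C(C)(C)CCC2=O
F5 | step 11 | allylsilane (C10 bearing CH2SiEt3, C10=C11, C12 cis to the silylmethyl group) | CC1=CC[C@H]2[C@@H]([C@@H]1CC/C=C(\C[Si](CC)(CC)CC)CC[C@@H]1O[C@@]1(C)CC[C@@H]1OC1(C)C)C(C)(C)CCC2=O
F6 | step 11 | rings A–D methylene ketone (C10=CH2, C19 ketone, O–C3 triethylsilyl ether) | CC1=CC[C@H]2[C@@H]([C@@H]1CC[C@H]1[C@]3(C)CC[C@H](O[Si](CC)(CC)CC)C(C)(C)O[C@H]3CCC1=C)C(C)(C)CCC2=O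
F7 | step 13 | bis(acetoxymercurio) diol (C10 and C19 carbinols each bearing CH2HgOAc; O–C3 triethylsilyl ether) | CC1=CC[C@H]2[C@@H]([C@@H]1CC[C@H]1[C@]3(C)CC[C@H](O[Si](CC)(CC)CC)C(C)(C)O[C@H]3CC[C@]1(C[Hg]OC(C)=O)O)C(C)(C)CC[C@]2(C[Hg]OC(C)=O)O
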